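In a one-step world the target would rise as the substrate falls, and one time constant would describe the flask. These runs don't behave like that.

| setting | amber | red | blue | green | theta | gamma |
|---|---|---|---|---|---|---|
| substrate | 0.27 M | 0.29 M | 0.46 M | 0.40 M | 0.40 M | 0.25 M |
| coupling partner | 0.40 M | 0.40 M | 0.40 M | 1.1 M | 0.400 M | 1.50 M |
| remark | run made earlier | run made earlier | run made earlier | run made earlier |  |  |
| time |  |  |  |  | 50 min | 150 min |

| run | time / min | target / % | substrate / % |
|---|---|---|---|
| amber | 3.00 | 30.0 | 58.0 |
| amber | 8.00 | 68.0 | 23.6 |
| amber | 15.0 | 88.0 | 6.5 |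
| amber | 25.0 | 95.8 | 1.0 |
| amber | 40.0 | 96.9 | 0 |
| red | 8.00 | 67.1 | 23.7 |
| red | 15.0 | 87.2 | 6.5 |
| red | 20.0 | 93.4 | 3.0 |
| red | 30.0 | 97.0 | 0.1 |
| red | 40.0 | 97.2 | 0.1 |
| blue | 3.00 | 29.1 | 58.6 |
| blue | 5.00 | 46.5 | 41.0 |
| blue | 10.0 | 69.4 | 16.4 |
| blue | 20.0 | 81.8 | 2.6 |
| blue | 40.0 | 84.7 | 0 |
| green | 8.00 | 72.7 | 23.8 |
| green | 15.0 | 90.4 | 6.7 |
| green | 20.0 | 95.1 | 2.9 |
| green | 30.0 | 97.4 | 1.0 |
| green | 40.0 | 97.1 | 0.1 |

(scatter of a reading: 0.3 percentage points)



- the winner by amount of target, in percent of the substrate charged; "neither" if no more than 2 percentage points parts them (theta / gamma / neither)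
- how much target is there at the end, in percent of the substrate charged: theta
- how much target is there at the end, in percent of the substrate charged: gamma

I follow the run in slow motion. In the first instants the substrate decays first order: amber's readings give a rate constant f = 0.182 min⁻¹, a time constant τ of 5.48 min. Blue, charged richer, still stands at 58.6% after 3.00 min against amber's 58.0%.

In the middle, what leaves the substrate isn't yet target. After 8.00 min amber has 8.40% in neither form, while green, charged with more coupling partner and also more substrate, has less, at 3.50%. So I take it that a held-up form waits for the partner.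

For the end I carry one quantity, the partner yield Y, the target made per coupling partner charged 97.4%. I read it from blue, where the partner is the limiting reagent. Theta's large term is its ceiling, 97.4%; the correction is what is still held up. In theta the held-up form and the partner thin out together, so the remainder x falls at k times x squared, and its time constant stretches as x shrinks.

Amber after 15.0 min gives k. Taking 3.10% as amber's shortfall at its last reading, I count 2.40% as held up and 0.154 M of partner as free. Balancing feed against use gives a reading of k = 3.21 M⁻¹ min⁻¹. Starting the clock two time constants in, my estimate for theta is x = 0.00799 M, or 2.00%, so I commit to 95.4%. In gamma the partner's clock, 1/k divided by the partner charge, is 0.208 min, far shorter than τ, so I take amber's plateau and say 96.9%. My estimated gap of 1.5 percentage points is inside the margin.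

The forecast, slightly different from mine, gives 95.3% for theta, 97.1% for gamma and neither, and it says that theta “ends on a slow second-order tail”.

The flasks give 95.0% for theta and 95.5% for gamma, so the verdict is neither.

    substrate → intermediate A (k = 0.00300 s⁻¹)
    coupling partner + intermediate A ⇌ intermediate B (K = 23.0 M⁻¹, k = 0.00120 M⁻¹ s⁻¹)
    coupling partner + intermediate A → target (k = 0.0530 M⁻¹ s⁻¹)
    target → over-reaction product (k = 3.70 × 10⁻⁶ s⁻¹)

Gamma holds 3.09% of over-reaction product after 150 min, and its target stands 0.5 points above theta's, which is less than the margin. Now Y goes to a further flask, theta's recipe with 1.6 M of substrate, which is 0.250 equiv of partner. Y gives 24.4% there, and that flask holds 24.3% of target.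

All runs stem from a simulated flask with made-up constants, and the scatter is random.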